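## Structural features

The target is a C20 prostanoid methyl ester with one carbocycle, a cyclopent-2-enone made of C8–C12 (C1 = ester carbon). C9 is the ketone, C10 carries bromine on the ring alkene C10=C11, and C12 is a quaternary carbinol carbon holding the acetoxy group and the (Z)-oct-2-enyl chain C13–C20. C8 is sp2 and starts an exocyclic 7Z alkene that runs through a 5E alkene into the C1–C4 ester chain, so the ketone is cross-conjugated. C12 (R) is the only stereocentre and has no stereogenic neighbour (C8 and C11 are sp2, C13 is a methylene), so nothing in the skeleton can relay its configuration. Fragile points are the electrophilic C11 of the 2-bromoenone, the 7Z alkene (drifts to 7E with light, acid or reversible conjugate addition), the skipped 14Z alkene (moves into conjugation with base), the tertiary allylic acetate and the methyl ester. The real difficulty is to make the oxygenated quaternary C12 in one absolute sense together with the 7Z geometry, and to put bromine on C10 without touching four other alkenes. The key step uses the fact that C8 is bonded to the C9 carbonyl carbon, to C12 and to the exocyclic sp2 carbon C7: this is what the central carbon of a C7=C8=C9 allene looks like after it has bonded to C12, and the oxygen such a closure leaves on C10 is the handle for the bromine.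

## Logic of the disconnections

29 to 28: the ester bond between the C12 oxygen and the acetyl group is cut. The tertiary allylic acetate is the most base-labile group, so it goes on last. The gain is that the C12 oxygen can travel as a silyl ether. The demand is acylation of a hindered tertiary alcohol without nucleophilic damage at C11.

28 to 27 to 25 (through 26): the O–CH3 bond and the oxidation level of C1 are taken back to a primary alcohol. An ester at C1 cannot coexist with the organolithium of the key step. The demand is oxidation of the primary alcohol beside a tertiary alcohol and an electron-poor dienone, and esterification without base.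

25 to 24: both O–Si bonds are cut in one operation. The demand is a fluoride source that is not basic.

24 to 23 to 22: the C10–Br bond is traced back to a C10–O bond. Electrophilic bromination of a C10–H enone would attack the other alkenes, whereas the enol oxygen left by the ring closure can be activated as a triflate and exchanged for bromide by metal insertion at that carbon only. The demand is insertion into the C10–O bond without change of alkene geometry.

22 to 21: the ring bond C8–C12 is cut (key step). The ring, the C12 centre and the 7Z alkene are traded for an acyclic ketone whose only stereo-elements are an allene axis and an enol ether geometry. The demand is conrotatory closure in one sense, with the axis, the 11E geometry and the silyl group intact until the bond forms.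

21 to 20 to 19 + 9: the C9–C10 bond is cut into an amide and a C9 organolithium, which divides the skeleton into C1–C9 and C10–C20. The demand is carbonyl addition faster than proton transfer from C13 of 9, and a configurationally stable axis in 19.

9 to 8: the O–Si bond of the enol ether is cut. The demand is E geometry and enolisation toward C11, not C13.

8 to 5 + 6 (through 7), and 5 to 3 + 4: the C10–N bond and then the C11–C12 bond are cut. C10 and C11 come from 4, and the whole C12–C20 part with its Z alkene comes from one acid. The demand is that the skipped alkene does not migrate.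

3 to 1 (through 2): only the oxidation level of C12 changes, back to a commercial alcohol.

19 to 18 to 17: the C9–Li bond goes back to C9–H, and the single enantiomer goes back to the racemate. No bond is cut in the second operation; the demand is a clean separation of the two axial enantiomers.

17 to 16: a formal hydrogen shift from C9 to C7 turns the allene into a propargylic ether. The demand is that isomerisation stops at the allene.

16 to 15 + 11: the sp2–sp bond C6–C7 is cut into an E alkenyl iodide and a terminal alkyne.

15 to 13 (through 14) to 12, and 11 to 10: the C6–I bond goes back to a terminal alkyne by hydrometalation, and the two O-protecting groups go back to commercial alkynols.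

## Other disconnections considered

Alternative 1: The cut is C11–C12 on a saturated ring. In the forward step a chiral triazolylidene carbene adds to the C11 aldehyde of the keto-aldehyde A1, and the acyl-anion equivalent attacks the C12 ketone (5-exo-trig crossed benzoin) to give the α-ketol A2.
- In its favour: C12 is set by a catalyst, and aldehyde–ketone benzoin closures to five-membered α-ketols are a well-behaved reaction class. On the source of chirality this alternative is the better one, because the chosen plan relies on a chromatographically resolved allene.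
- Against it here: A2 is far from the target. Its ketone sits at C11 where the target has an alkene CH, C9 is a ketal, C10 has no bromine, C8 has no alkylidene, and only a two-carbon stub of the octenyl chain is present. A1 also has an oxygen β to the aldehyde and an enolisable methylene between ketone and ketal, so β-elimination and aldol closure can compete with the umpolung.
- Comparison: structurally it addresses C12 only, while the chosen step delivers ring, C12 and 7Z together. Mechanistically it is a catalyst-controlled polar addition against a substrate-controlled pericyclic closure, and neither has precedent on the exact substrate, so they are equal there. In step economy it is clearly worse: carbonyl transposition, bromination, a Z-Wittig reaction and an aldol condensation with no control of 7Z would follow.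

Alternative 2: The cuts are C9–C10, C8–C9 and C6–C7 in one step. Zerovalent palladium inserts into the carbon–iodine bond of the geminal bromo-iodo enyne A3, CO insertion gives an acylpalladium that adds syn across the C7≡C8 alkyne (5-exo-dig), and the alkenylpalladium is coupled with the stannane A4 to give A5.
- In its favour: three bonds and the ring form at once, and bromine and the methyl ester are already in place. The endgame would be a silyl-to-acetyl exchange only, so on steps after the key step and on avoiding the enol-to-bromide detour it is better than the chosen plan. The 7Z geometry follows from syn addition as inherently as it does from torquoselectivity (equal).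
- Against it here: the step creates no stereocentre, so the fully substituted C12 ether of A3 must be made enantiopure beforehand, which only moves the hard problem. Iodine must sit cis to the quaternary carbon, the hindered position. The acylpalladium can couple with A4 before it cyclises. A5 is itself a 2-bromoenone open to a second insertion. CO and tin are hazardous.
- Comparison: more convergent in structure, less secure in mechanism (three competing organopalladium steps against one electrocyclisation), and shorter only if A3 were easy to obtain.

Alternative 3: The cuts are C9–C10 and C10–C11 (one-carbon insertion). The prochiral cyclobutanone A6 is desymmetrised by enantioselective deprotonation and trapped as the silyloxycyclobutene A7; dibromocarbene adds to C9=C11, the bicyclo[2.1.0]pentane opens with loss of bromide, and loss of Me3SiBr gives the bromoenone A8.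
- In its favour: bromine arrives with C10, regiospecifically and without triflate or nickel, which is better than the chosen plan on that point. Dihalocarbene ring expansion of silyloxycycloalkenes is a known reaction class and the reagents are cheap.
- Against it here: the enantiotopic methylenes of A6 differ only through a remote silyloxy-versus-alkyl difference, so discrimination is uncertain. Dibromocarbene would also add to the C14=C15 alkene. A8 lacks C1–C7, which would have to be added by aldol condensation on a base-sensitive bromoenone with no control of 7Z.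
- Comparison: structurally it solves C10–Br best and the exocyclic alkene not at all. Both plans use a pericyclic event with a fixed rotational sense (equal). Stereocontrol comes from an external chiral base instead of an axis. The step count is similar, but the route ends in an uncontrolled olefination.

Key step: step 11

Remark (stereochemical check): the (aR) axis of 18, the 11E enol ether of 9, outward rotation of C6 and the 12R, 7Z outcome in 22 were re-derived and belong together; the precursor and product structures needed no correction. The C9 oxygen is cross-conjugated in the open cation and acts as a donor only after closure.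

Assumption: the allene is obtained as one enantiomer by chromatography on a chiral phase, because no stereospecific synthesis of 3-substituted 1-(alkoxymethoxy)allenes is established. Prostanoid numbering is used for all intermediates.

## Route

Step 1
Reactants: 1 (3Z)-non-3-en-1-ol
Product: 3 (3Z)-non-3-enoic acid, via (3Z)-non-3-enal 2 (not isolated)
Conditions: CrO3, H2SO4, H2O, acetone, 0 °C
Reagents that add atoms: water, O
Why: Jones oxidation; the aldehyde is oxidised through its hydrate faster than the β,γ-alkene can move into conjugation in cold aqueous acid, so the 3Z alkene should stay in place.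

Step 2
Reactants: 3 (3Z)-non-3-enoic acid; 4 Meldrum's acid
Product: 5 5-[(3Z)-1-hydroxynon-3-en-1-ylidene]-2,2-dimethyl-1,3-dioxane-4,6-dione
Conditions: DCC, DMAP, CH2Cl2, 0 °C to rt
Reagents that add atoms: none
Why: Carbodiimide-mediated C-acylation of Meldrum's acid with DMAP as acyl-transfer catalyst; the product is the stable enol and adds C10 and C11 to the C12–C20 acid.

Step 3
Reactants: 5 acyl Meldrum's acid; 6 morpholine
Product: 8 (5Z)-1-(morpholin-4-yl)undec-5-ene-1,3-dione, via acylketene 7 (not isolated)
Conditions: toluene, 80 °C
Reagents that add atoms: none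
Why: Thermal fragmentation of the acyl Meldrum's acid releases acetone and CO2 and gives an acylketene that the amine captures (aminolysis of acyl Meldrum's acids to β-keto amides); the neutral conditions leave the skipped Z alkene alone.

Step 4
Reactants: 8 (5Z)-1-(morpholin-4-yl)undec-5-ene-1,3-dione
Product: 9 (2E,5Z)-3-[(tert-butyldimethylsilyl)oxy]-1-(morpholin-4-yl)undeca-2,5-dien-1-one
Conditions: TBSOTf, Et3N, CH2Cl2, −78 to 0 °C
Reagents that add atoms: tert-butyldimethylsilyl trifluoromethanesulfonate, CC(C)(C)[Si](C)(C)OS(=O)(=O)C(F)(F)F
Why: O-Silylation at the more acidic C11 side of the β-dicarbonyl unit through a non-chelated ammonium enolate; dipole minimisation in the open enolate favours the E enol ether (silyloxy trans to the amide carbonyl), as in amine-mediated enol sulfonylation and phosphorylation of β-keto esters. Any Z isomer is removed by chromatography.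

Step 5
Reactants: 10 prop-2-yn-1-ol
Product: 11 3-(methoxymethoxy)prop-1-yne
Conditions: MOMCl, i-Pr2NEt, CH2Cl2, 0 °C to rt
Reagents that add atoms: chloromethyl methyl ether, COCCl
Why: O-Alkylation of a primary alcohol with a chloromethyl ether and a hindered amine base (acetal protection).

Step 6
Reactants: 12 hex-5-yn-1-ol
Product: 13 tert-butyl(hex-5-yn-1-yloxy)diphenylsilane
Conditions: TBDPSCl, imidazole, DMF, rt
Reagents that add atoms: tert-butyldiphenylsilyl chloride, CC(C)(C)[Si](Cl)(c1ccccc1)c1ccccc1
Why: Standard silylation of a primary alcohol; this ether tolerates organolithium, base and the acid of the key step and gives the allene a chromophore for the resolution.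

Step 7
Reactants: 13 tert-butyl(hex-5-yn-1-yloxy)diphenylsilane
Product: 15 tert-butyl{[(5E)-6-iodohex-5-en-1-yl]oxy}diphenylsilane, via alkenylzirconocene chloride 14 (not isolated)
Conditions: Cp2Zr(H)Cl, THF, rt; then I2, 0 °C
Reagents that add atoms: iodine, II
Why: Hydrozirconation of the terminal alkyne is syn and puts zirconium on the terminal carbon; iodinolysis of the carbon–zirconium bond with retention gives the E alkenyl iodide.

Step 8
Reactants: 15 tert-butyl{[(5E)-6-iodohex-5-en-1-yl]oxy}diphenylsilane; 11 3-(methoxymethoxy)prop-1-yne
Product: 16 tert-butyl{[(5E)-9-(methoxymethoxy)non-5-en-7-yn-1-yl]oxy}diphenylsilane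
Conditions: PdCl2(PPh3)2 (cat.), CuI (cat.), Et3N, THF, rt
Reagents that add atoms: none
Why: Sonogashira coupling of an alkenyl iodide with a terminal alkyne forms C6–C7 with retention of the E geometry; acetal and silyl ether are inert.

Step 9
Reactants: 16 tert-butyl{[(5E)-9-(methoxymethoxy)non-5-en-7-yn-1-yl]oxy}diphenylsilane
Product: 17 rac-tert-butyl{[(5E)-9-(methoxymethoxy)nona-5,7,8-trien-1-yl]oxy}diphenylsilane
Conditions: KOt-Bu (cat.), DMSO–THF, 0 °C to rt
Reagents that add atoms: none
Why: Base-catalysed propargyl ether to allenyl ether isomerisation: the C9 protons (propargylic and α to oxygen) are the most acidic, and reprotonation at C7 gives the allene conjugated with both the ether oxygen and the C5=C6 alkene. Catalytic base, low temperature and short contact are meant to stop further prototropy.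

Step 10
Reactants: 17 rac-tert-butyl{[(5E)-9-(methoxymethoxy)nona-5,7,8-trien-1-yl]oxy}diphenylsilane
Product: 18 (aR)-tert-butyl{[(5E)-9-(methoxymethoxy)nona-5,7,8-trien-1-yl]oxy}diphenylsilane
Conditions: preparative HPLC, cellulose tris(3,5-dimethylphenylcarbamate) phase, hexane–i-PrOH, rt
Reagents that add atoms: none
Why: The 1,3-disubstituted allene is axially chiral and configurationally stable as the neutral compound, so its enantiomers can be separated on a polysaccharide chiral phase under neutral conditions; the other enantiomer is kept (see the fallback for step 4).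

Step 11
Reactants: 18 (aR)-allene; 9 (2E,5Z)-3-[(tert-butyldimethylsilyl)oxy]-1-(morpholin-4-yl)undeca-2,5-dien-1-one
Product: 22 (5E,7Z,12R,14Z)-12-[(tert-butyldimethylsilyl)oxy]-1-[(tert-butyldiphenylsilyl)oxy]-10-hydroxyprosta-5,7,10,14-tetraen-9-one, via lithioallene 19 (not isolated), via lithium hemiaminal adduct 20 (not isolated), via allenyl vinyl ketone 21 (not isolated)
Conditions: n-BuLi, THF, −78 °C; 9, −78 to −40 °C; aq. KH2PO4, −78 °C to rt
Reagents that add atoms: none
Why: Deprotonation of 18 at the oxygen-bearing C9 gives 19 with the axis intact, and its addition to the morpholine amide gives the chelated adduct 20, which holds until the quench so that no second addition occurs. Mild acid releases ketone 21 and protonates its C10 carbonyl to a hydroxypentadienyl cation over C8–C12, to which the C12 silyloxy group is a direct donor. A thermal 4π conrotatory electrocyclisation joins C8 and C12 and closes the only ring, the cyclopentenone C8–C12; the 2-oxyallyl cation so formed loses the methoxymethyl group from the C9 oxygen, which gives the C9 ketone and leaves C10 as an enol. The closest known reaction type is the allene ether Nazarov cyclisation of α-(alkoxymethoxy)allenyl vinyl ketones made from lithioallenes and morpholine enamides, including axis-to-centre chirality transfer with 3-substituted allenes; a silyloxy group on the closing terminus is the element without precedent. C12 is set by torquoselectivity: the conrotatory sense that turns the dienyl substituent on C7 away from C12 is preferred, and with the (aR) axis and the E enol ether (C13 inside, silyloxy outside) this sense gives 12R. The same rotation leaves C6 cis to C9, which is 7Z. The step needs a configurationally stable 19 (hence −78 °C), retention of the 11E geometry in the cation and retention of the silyl group; the buffered weak acid and the bulk of the tert-butyldimethylsilyl group are chosen for this.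

Step 12
Reactants: 22 (5E,7Z,12R,14Z)-12-[(tert-butyldimethylsilyl)oxy]-1-[(tert-butyldiphenylsilyl)oxy]-10-hydroxyprosta-5,7,10,14-tetraen-9-one
Product: 23 (5E,7Z,12R,14Z)-12-[(tert-butyldimethylsilyl)oxy]-1-[(tert-butyldiphenylsilyl)oxy]-9-oxoprosta-5,7,10,14-tetraen-10-yl trifluoromethanesulfonate
Conditions: PhNTf2, Et3N, DMAP (cat.), CH2Cl2, 0 °C to rt
Reagents that add atoms: N-phenylbis(trifluoromethanesulfonimide), O=S(=O)(N(c1ccccc1)S(=O)(=O)C(F)(F)F)C(F)(F)F
Why: O-Sulfonylation of the acidic enol of a 2-hydroxycyclopentenone; only this enol can exist because C8 has no hydrogen, so the triflate forms at C10 alone.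

Step 13
Reactants: 23 C10 enol triflate
Product: 24 (5E,7Z,12R,14Z)-10-bromo-12-[(tert-butyldimethylsilyl)oxy]-1-[(tert-butyldiphenylsilyl)oxy]prosta-5,7,10,14-tetraen-9-one
Conditions: Ni(cod)2 (cat.), LiBr, DMA–THF, rt
Reagents that add atoms: lithium bromide, [Li+].[Br-]
Why: Nickel-catalysed halogenation of an enol triflate: zerovalent nickel inserts into the activated C10–O bond, triflate is exchanged for bromide on divalent nickel, and C–Br reductive elimination follows; excess LiBr drives the exchange and the neutral conditions spare silyl ethers and alkene geometry.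

Step 14
Reactants: 24 C10 bromide
Product: 25 (5E,7Z,12R,14Z)-10-bromo-1,12-dihydroxyprosta-5,7,10,14-tetraen-9-one
Conditions: HF·pyridine, THF, 0 °C to rt
Reagents that add atoms: none
Why: Fluoride-driven cleavage of both silyl ethers under weakly acidic conditions; C12 does not ionise because the cation would be a destabilised cyclopentadienone-type cation, so its configuration is kept.

Step 15
Reactants: 25 diol
Product: 27 (5E,7Z,12R,14Z)-10-bromo-12-hydroxy-9-oxoprosta-5,7,10,14-tetraen-1-oic acid, via C1 aldehyde 26 (not isolated)
Conditions: TEMPO (cat.), PhI(OAc)2, MeCN–H2O (pH 7), rt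
Reagents that add atoms: water, O
Why: Oxoammonium-mediated oxidation is selective for the primary alcohol and carries the aldehyde hydrate on to the acid; the tertiary alcohol cannot be oxidised and the electron-poor alkenes are not attacked.

Step 16
Reactants: 27 carboxylic acid
Product: 28 methyl (5E,7Z,12R,14Z)-10-bromo-12-hydroxy-9-oxoprosta-5,7,10,14-tetraen-1-oate
Conditions: TMSCHN2, MeOH–toluene, 0 °C
Reagents that add atoms: (trimethylsilyl)diazomethane, C[Si](C)(C)C=[N+]=[N-]
Why: Base-free O-methylation of the acid by diazomethane released in situ; a slight excess and short contact at 0 °C are meant to keep dipolar addition to the bromoenone from competing.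

Step 17
Reactants: 28 methyl (5E,7Z,12R,14Z)-10-bromo-12-hydroxy-9-oxoprosta-5,7,10,14-tetraen-1-oate
Product: 29 methyl (5E,7Z,12R,14Z)-12-acetoxy-10-bromo-9-oxoprosta-5,7,10,14-tetraen-1-oate
Conditions: Ac2O, DMAP, Et3N, CH2Cl2, rt
Reagents that add atoms: acetic anhydride, CC(=O)OC(C)=O
Why: DMAP-catalysed acylation of the tertiary allylic alcohol on oxygen; no bond to C12 is broken, so the 12R configuration is retained.

## Compound list

1 | (3Z)-non-3-en-1-ol | CCCCC/C=C\CCO | starting material
2 | (3Z)-non-3-enal | CCCCC/C=C\CC=O | intermediate
3 | (3Z)-non-3-enoic acid | CCCCC/C=C\CC(=O)O | intermediate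
4 | Meldrum's acid (2,2-dimethyl-1,3-dioxane-4,6-dione) | CC1(C)OC(=O)CC(=O)O1 | starting material
5 | 5-[(3Z)-1-hydroxynon-3-en-1-ylidene]-2,2-dimethyl-1,3-dioxane-4,6-dione | CCCCC/C=C\CC(O)=C1C(=O)OC(C)(C)OC1=O | intermediate
6 | morpholine | C1COCCN1 | starting material
7 | (5Z)-undeca-1,5-diene-1,3-dione (acylketene) | CCCCC/C=C\CC(=O)C=C=O | intermediate
8 | (5Z)-1-(morpholin-4-yl)undec-5-ene-1,3-dione | CCCCC/C=C\CC(=O)CC(=O)N1CCOCC1 | intermediate
9 | (2E,5Z)-3-[(tert-butyldimethylsilyl)oxy]-1-(morpholin-4-yl)undeca-2,5-dien-1-one | O=C(/C=C(/O[Si](C)(C)C(C)(C)C)C/C=C\CCCCC)N1CCOCC1 | intermediate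
10 | prop-2-yn-1-ol | C#CCO | starting material
11 | 3-(methoxymethoxy)prop-1-yne | C#CCOCOC | intermediate
12 | hex-5-yn-1-ol | C#CCCCCO | starting material
13 | tert-butyl(hex-5-yn-1-yloxy)diphenylsilane | C#CCCCCO[Si](c1ccccc1)(c1ccccc1)C(C)(C)C | intermediate
14 | chlorobis(cyclopentadienyl)[(1E)-6-(tert-butyldiphenylsilyloxy)hex-1-en-1-yl]zirconium | Cl[Zr](/C=C/CCCCO[Si](c1ccccc1)(c1ccccc1)C(C)(C)C)(C1C=CC=C1)C1C=CC=C1 | intermediate
15 | tert-butyl{[(5E)-6-iodohex-5-en-1-yl]oxy}diphenylsilane | I/C=C/CCCCO[Si](c1ccccc1)(c1ccccc1)C(C)(C)C | intermediate
16 | tert-butyl{[(5E)-9-(methoxymethoxy)non-5-en-7-yn-1-yl]oxy}diphenylsilane | COCOCC#C/C=C/CCCCO[Si](c1ccccc1)(c1ccccc1)C(C)(C)C | intermediate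
17 | rac-tert-butyl{[(5E)-9-(methoxymethoxy)nona-5,7,8-trien-1-yl]oxy}diphenylsilane | COCOC=C=C/C=C/CCCCO[Si](c1ccccc1)(c1ccccc1)C(C)(C)C | intermediate
18 | (aR)-tert-butyl{[(5E)-9-(methoxymethoxy)nona-5,7,8-trien-1-yl]oxy}diphenylsilane | COCOC([H])=[C@]=C([H])/C=C/CCCCO[Si](c1ccccc1)(c1ccccc1)C(C)(C)C | intermediate
19 | C9-lithio derivative of 18 (axis retained) | COCOC([Li])=[C@]=C([H])/C=C/CCCCO[Si](c1ccccc1)(c1ccccc1)C(C)(C)C | intermediate
20 | lithium (5E,11E,14Z)-12-[(tert-butyldimethylsilyl)oxy]-1-[(tert-butyldiphenylsilyl)oxy]-9-(methoxymethoxy)-10-(morpholin-4-yl)icosa-5,7,8,11,14-pentaen-10-olate (axis as in 18, C10 unspecified) | COCOC(C(O[Li])(N1CCOCC1)/C=C(/O[Si](C)(C)C(C)(C)C)C/C=C\CCCCC)=[C@]=C([H])/C=C/CCCCO[Si](c1ccccc1)(c1ccccc1)C(C)(C)C | intermediate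
21 | (5E,11E,14Z)-12-[(tert-butyldimethylsilyl)oxy]-1-[(tert-butyldiphenylsilyl)oxy]-9-(methoxymethoxy)icosa-5,7,8,11,14-pentaen-10-one, (aR) axis at C7=C8=C9 | COCOC(C(=O)/C=C(/O[Si](C)(C)C(C)(C)C)C/C=C\CCCCC)=[C@]=C([H])/C=C/CCCCO[Si](c1ccccc1)(c1ccccc1)C(C)(C)C | intermediate
22 | (5E,7Z,12R,14Z)-12-[(tert-butyldimethylsilyl)oxy]-1-[(tert-butyldiphenylsilyl)oxy]-10-hydroxyprosta-5,7,10,14-tetraen-9-one | CCCCC/C=C\C[C@@]1(O[Si](C)(C)C(C)(C)C)C=C(O)C(=O)/C1=C\C=C\CCCCO[Si](c2ccccc2)(c2ccccc2)C(C)(C)C | intermediate
23 | (5E,7Z,12R,14Z)-12-[(tert-butyldimethylsilyl)oxy]-1-[(tert-butyldiphenylsilyl)oxy]-9-oxoprosta-5,7,10,14-tetraen-10-yl trifluoromethanesulfonate | CCCCC/C=C\C[C@@]1(O[Si](C)(C)C(C)(C)C)C=C(OS(=O)(=O)C(F)(F)F)C(=O)/C1=C\C=C\CCCCO[Si](c2ccccc2)(c2ccccc2)C(C)(C)C | intermediate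
24 | (5E,7Z,12R,14Z)-10-bromo-12-[(tert-butyldimethylsilyl)oxy]-1-[(tert-butyldiphenylsilyl)oxy]prosta-5,7,10,14-tetraen-9-one | CCCCC/C=C\C[C@@]1(O[Si](C)(C)C(C)(C)C)C=C(Br)C(=O)/C1=C\C=C\CCCCO[Si](c2ccccc2)(c2ccccc2)C(C)(C)C | intermediate
25 | (5E,7Z,12R,14Z)-10-bromo-1,12-dihydroxyprosta-5,7,10,14-tetraen-9-one | CCCCC/C=C\C[C@@]1(O)C=C(Br)C(=O)/C1=C\C=C\CCCCO | intermediate
26 | (5E,7Z,12R,14Z)-10-bromo-12-hydroxy-9-oxoprosta-5,7,10,14-tetraen-1-al | CCCCC/C=C\C[C@@]1(O)C=C(Br)C(=O)/C1=C\C=C\CCCC=O | intermediate
27 | (5E,7Z,12R,14Z)-10-bromo-12-hydroxy-9-oxoprosta-5,7,10,14-tetraen-1-oic acid | CCCCC/C=C\C[C@@]1(O)C=C(Br)C(=O)/C1=C\C=C\CCCC(=O)O | intermediate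
28 | methyl (5E,7Z,12R,14Z)-10-bromo-12-hydroxy-9-oxoprosta-5,7,10,14-tetraen-1-oate | CCCCC/C=C\C[C@@]1(O)C=C(Br)C(=O)/C1=C\C=C\CCCC(=O)OC | intermediate
29 | methyl (5E,7Z,12R,14Z)-12-acetoxy-10-bromo-9-oxoprosta-5,7,10,14-tetraen-1-oate | CCCCC/C=C\C[C@@]1(OC(C)=O)C=C(Br)C(=O)/C1=C\C=C\CCCC(=O)OC | target

## Step count and least certain steps

Total: 17 steps, convergent. Longest linear sequence: 12 steps (steps 6 to 17, from 12 to 29).

Step 11 (key step).
- What may go wrong: the most likely failure is silyl transfer from the C12 oxygen to water or phosphate once the carbonyl is protonated. The cation is a silylated vinylogous ester, and the aqueous acid needed to break down adduct 20 is exactly the medium that favours this loss. The resulting 1,3-diketone would not close through carbon.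
- Further risks: rotation about C11–C12 in the delocalised cation would erode control of C12. Leakage of 19 into its propargylic form would erode the axis, which the vinyl group on C7 makes easier. Proton abstraction from the doubly allylic C13 of 9 could compete with addition.
- Fallback: bring C10 in at the aldehyde level, so that 21 is made by a neutral oxidation and is cyclised as an isolated compound without water. It sets out from 9 and 19. Reduction of 9 with i-Bu2AlH at −78 °C (morpholine amides stop at the aldehyde) should give the enal (2E,5Z)-3-[(tert-butyldimethylsilyl)oxy]undeca-2,5-dienal F1. Addition of 19 to this aldehyde, which is faster and less prone to proton transfer than addition to the amide, should give the allenyl carbinol F2 as both C10 epimers. Oxidation with MnO2 in CH2Cl2 should give 21. Closure with a catalytic amount of HNTf2 in CH2Cl2 containing hexafluoroisopropanol as trap for the methoxymethyl cation, at low temperature, comes back to the route at 22. If geometry erosion is the limit, the mirror-image pairing under step 4 applies.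

Step 9.
- What may go wrong: over-isomerisation. The C4 protons of 17 are allylic to the conjugated system, and further prototropy to a 1-alkoxytriene is thermodynamically downhill; incomplete conversion of 16 is the other side of the same window.
- Fallback: build the allene by cross-coupling instead of equilibration. It sets out from 11 and 15. Catalytic KOt-Bu should convert 11 into (methoxymethoxy)allene F3. Lithiation with n-BuLi and Me3SiCl should give the C9-silyl allene F4. A second lithiation, now at the free terminus, transmetalation with ZnCl2 and Negishi coupling with 15 under Pd(PPh3)4 should give the silylated vinylallene F5. One equivalent of Bu4NF at −20 °C (the primary silyl ether is slower to cleave) comes back to the route at 17.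

Step 4.
- What may go wrong: poor control of enol ether geometry, or formation of the Z isomer as the main product, and partial enolisation toward C13.
- Fallback: use the mirror-image pairing, which converges on the same product by the same torquoselectivity. It sets out from 8 and from the second fraction of step 10. A chelated sodium enolate (NaH, then TBSCl, THF) should give the Z enol ether F6. The (aS)-allene F7 is lithiated to F8, added to F6 to give the adduct F9, and released as the ketone F10. In F10 the silyloxy group is inside and C13 outside, so the antipodal axis turns C6 outward in the opposite sense and again places oxygen and octenyl for 12R and 7Z. The fallback comes back to the route at 22.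

Step 13.
- What may go wrong: reduction of the triflate to the C10–H enone, re-insertion of nickel into the product bromide with homocoupling, or sequestration of zerovalent nickel by the dienone.
- Fallback: a two-step exchange through tin. It sets out from 23. Pd(PPh3)4, Me3SnSnMe3 and LiCl in THF should give the C10 stannane F11. Bromodestannylation with N-bromosuccinimide at 0 °C, ipso and faster than attack on the other alkenes, comes back to the route at 24.

## Further compounds

F1 | step 11 | (2E,5Z)-3-[(tert-butyldimethylsilyl)oxy]undeca-2,5-dienal | O=C/C=C(/O[Si](C)(C)C(C)(C)C)C/C=C\CCCCC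
F2 | step 11 | (5E,11E,14Z)-12-[(tert-butyldimethylsilyl)oxy]-1-[(tert-butyldiphenylsilyl)oxy]-9-(methoxymethoxy)icosa-5,7,8,11,14-pentaen-10-ol, (aR) axis, both C10 epimers | COCOC(C(O)/C=C(/O[Si](C)(C)C(C)(C)C)C/C=C\CCCCC)=[C@]=C([H])/C=C/CCCCO[Si](c1ccccc1)(c1ccccc1)C(C)(C)C
F3 | step 9 | 1-(methoxymethoxy)propa-1,2-diene | COCOC=C=C
F4 | step 9 | [1-(methoxymethoxy)propa-1,2-dien-1-yl]trimethylsilane | COCOC(=C=C)[Si](C)(C)C
F5 | step 9 | rac-tert-butyl{[(5E)-9-(methoxymethoxy)-9-(trimethylsilyl)nona-5,7,8-trien-1-yl]oxy}diphenylsilane | COCOC(=C=C/C=C/CCCCO[Si](c1ccccc1)(c1ccccc1)C(C)(C)C)[Si](C)(C)C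
F6 | step 4 | (2Z,5Z)-3-[(tert-butyldimethylsilyl)oxy]-1-(morpholin-4-yl)undeca-2,5-dien-1-one | O=C(/C=C(\O[Si](C)(C)C(C)(C)C)C/C=C\CCCCC)N1CCOCC1
F7 | step 4 | (aS)-tert-butyl{[(5E)-9-(methoxymethoxy)nona-5,7,8-trien-1-yl]oxy}diphenylsilane | COCOC([H])=[C@@]=C([H])/C=C/CCCCO[Si](c1ccccc1)(c1ccccc1)C(C)(C)C
F8 | step 4 | C9-lithio derivative of the (aS)-allene | COCOC([Li])=[C@@]=C([H])/C=C/CCCCO[Si](c1ccccc1)(c1ccccc1)C(C)(C)C
F9 | step 4 | lithium hemiaminal adduct of the (aS)-lithioallene and the Z enol ether amide | COCOC(C(O[Li])(N1CCOCC1)/C=C(\O[Si](C)(C)C(C)(C)C)C/C=C\CCCCC)=[C@@]=C([H])/C=C/CCCCO[Si](c1ccccc1)(c1ccccc1)C(C)(C)C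
F10 | step 4 | (5E,11Z,14Z)-12-[(tert-butyldimethylsilyl)oxy]-1-[(tert-butyldiphenylsilyl)oxy]-9-(methoxymethoxy)icosa-5,7,8,11,14-pentaen-10-one, (aS) axis | COCOC(C(=O)/C=C(\O[Si](C)(C)C(C)(C)C)C/C=C\CCCCC)=[C@@]=C([H])/C=C/CCCCO[Si](c1ccccc1)(c1ccccc1)C(C)(C)C
F11 | step 13 | (5E,7Z,12R,14Z)-12-[(tert-butyldimethylsilyl)oxy]-1-[(tert-butyldiphenylsilyl)oxy]-10-(trimethylstannyl)prosta-5,7,10,14-tetraen-9-one | CCCCC/C=C\C[C@@]1(O[Si](C)(C)C(C)(C)C)C=C([Sn](C)(C)C)C(=O)/C1=C\C=C\CCCCO[Si](c2ccccc2)(c2ccccc2)C(C)(C)C
A1 | alternative 1 | 2-{2-[4-(4-methoxybenzyloxy)-2-oxobutyl]-1,3-dioxolan-2-yl}acetaldehyde | COc1ccc(COCCC(=O)CC2(CC=O)OCCO2)cc1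
A2 | alternative 1 | 2-hydroxy-2-[2-(4-methoxybenzyloxy)ethyl]cyclopentanone 4-ethylene ketal | COc1ccc(COCC[C@@]2(O)C(=O)CC3(OCCO3)C2)cc1
A3 | alternative 2 | (1Z,5Z)-1-bromo-3-ethynyl-1-iodo-3-[(triethylsilyl)oxy]undeca-1,5-diene, C3 as drawn | CCCCC/C=C\C[C@@](C#C)(O[Si](CC)(CC)CC)/C=C(/Br)I
A4 | alternative 2 | methyl (5E)-6-(tributylstannyl)hex-5-enoate | CCCC[Sn](CCCC)(CCCC)/C=C/CCCC(=O)OC
A5 | alternative 2 | methyl (5E,7Z,12R,14Z)-10-bromo-9-oxo-12-[(triethylsilyl)oxy]prosta-5,7,10,14-tetraen-1-oate | CCCCC/C=C\C[C@@]1(O[Si](CC)(CC)CC)C=C(Br)C(=O)/C1=C\C=C\CCCC(=O)OC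
A6 | alternative 3 | 3-[(tert-butyldimethylsilyl)oxy]-3-[(2Z)-oct-2-en-1-yl]cyclobutan-1-one | CCCCC/C=C\CC1(O[Si](C)(C)C(C)(C)C)CC(=O)C1
A7 | alternative 3 | 3-[(tert-butyldimethylsilyl)oxy]-3-[(2Z)-oct-2-en-1-yl]-1-[(trimethylsilyl)oxy]cyclobut-1-ene, C3 as drawn | CCCCC/C=C\C[C@@]1(O[Si](C)(C)C(C)(C)C)C=C(O[Si](C)(C)C)C1
A8 | alternative 3 | 2-bromo-4-[(tert-butyldimethylsilyl)oxy]-4-[(2Z)-oct-2-en-1-yl]cyclopent-2-en-1-one | CCCCC/C=C\C[C@@]1(O[Si](C)(C)C(C)(C)C)C=C(Br)C(=O)C1
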